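The isoflavone is disconnected at O1–C2 and, decisively, at C3–C4: C3 carries both ring B and the C4 carbonyl bound to ring A, while C2 is a lone formyl-level carbon. This 1,2-diarylpropane array is what results when the ring A aroyl group of a chalcone epoxide moves from the α- to the β-carbon. A single Lewis acid step thus turns the readily assembled 1,3-diarylpropane skeleton into the isoflavone skeleton and unmasks C2 as an aldehyde. The precursor is the racemic trans-epoxide of a chalcone bearing an acid-labile methoxymethyl ether on the future O1 and benzyl ethers on the C5 and C7 oxygens.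

Key step: step 9

Remark on the chemistry: the target is achiral; epoxide 14 and keto aldehyde 15 are carried as racemates, and their stereocentres vanish when ring C becomes aromatic.

Step 1
Reactants: 1 methyl 3,5-dihydroxy-4-methoxybenzoate; 2 benzyl bromide
Product: 3 methyl 3,5-bis(benzyloxy)-4-methoxybenzoate
Conditions: BnBr (2.3 equiv), K2CO3, DMF, 60 °C
Reagents that add atoms: benzyl bromide (second equivalent of 2), BrCc1ccccc1
Why: Twofold Williamson ether synthesis: each of the two equivalent phenoxides of the symmetric diol is alkylated by one equivalent of the reactive benzylic bromide, and the methyl ester is inert to K2CO3 in dry DMF.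

Step 2
Reactants: 3 methyl 3,5-bis(benzyloxy)-4-methoxybenzoate
Product: 4 [3,5-bis(benzyloxy)-4-methoxyphenyl]methanol
Conditions: LiAlH4, THF, 0 °C to rt; then H2O
Reagents that add atoms: none
Why: Hydride reduction of the ester to the primary benzylic alcohol with LiAlH4, to which aryl benzyl and methyl ethers are inert.

Step 3
Reactants: 4 [3,5-bis(benzyloxy)-4-methoxyphenyl]methanol
Product: 5 3,5-bis(benzyloxy)-4-methoxybenzaldehyde
Conditions: activated MnO2 (excess), CH2Cl2, rt
Reagents that add atoms: none
Why: Selective oxidation of a benzylic alcohol with MnO2, which stops at the aldehyde and leaves the ethers untouched.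

Step 4
Reactants: 5 3,5-bis(benzyloxy)-4-methoxybenzaldehyde
Product: 7 3,5-bis(benzyloxy)-4-methoxyphenol, via aryl formate 6 (not isolated)
Conditions: mCPBA, CH2Cl2, rt; then K2CO3 (cat.), MeOH, rt
Reagents that add atoms: meta-chloroperoxybenzoic acid, OOC(=O)c1cccc(Cl)c1
Why: Baeyer–Villiger oxidation in which the electron-rich aryl group migrates in preference to hydride (the Dakin-type course known for 3,4,5-trialkoxybenzaldehydes), followed by mild methanolysis of the formate, so that the carbon substituent is exchanged for the phenolic oxygen that becomes O1.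

Step 5
Reactants: 7 3,5-bis(benzyloxy)-4-methoxyphenol
Product: 8 1,3-bis(benzyloxy)-2-methoxy-5-(methoxymethoxy)benzene
Conditions: NaH, THF, 0 °C; then MOMCl, 0 °C to rt
Reagents that add atoms: chloromethyl methyl ether, COCCl
Why: O-alkylation of the sodium phenoxide with the highly reactive chloromethyl ether gives the MOM acetal, which later directs lithiation, resists the basic steps and finally serves as the only acid-labile oxygen mask on ring A.

Step 6
Reactants: 8 1,3-bis(benzyloxy)-2-methoxy-5-(methoxymethoxy)benzene; 9 N-methoxy-N-methylacetamide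
Product: 11 1-[4,6-bis(benzyloxy)-5-methoxy-2-(methoxymethoxy)phenyl]ethan-1-one, via aryllithium 10 (not isolated)
Conditions: n-BuLi, THF, −20 to 0 °C; then 9, −78 °C to rt; then H2O
Reagents that add atoms: none
Why: Directed ortho-metalation: the two ring C–H bonds are equivalent by symmetry and each lies between the strongly directing OMOM group and a benzyloxy group, so a single aryllithium should form, and its acylation with the Weinreb amide stops at the ketone because the chelated tetrahedral adduct collapses only on aqueous work-up.

Step 7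
Reactants: 11 1-[4,6-bis(benzyloxy)-5-methoxy-2-(methoxymethoxy)phenyl]ethan-1-one; 12 2,3,4-trimethoxybenzaldehyde
Product: 13 (E)-1-[4,6-bis(benzyloxy)-5-methoxy-2-(methoxymethoxy)phenyl]-3-(2,3,4-trimethoxyphenyl)prop-2-en-1-one
Conditions: KOH, EtOH/THF, rt
Reagents that add atoms: none
Why: Claisen–Schmidt condensation: the ketone is the only enolisable partner and the aldehyde the only electrophile, E1cB dehydration of the aldol should give the (E)-enone, and the masked ortho oxygens exclude cyclisation to a flavanone.

Step 8
Reactants: 13 (E)-1-[4,6-bis(benzyloxy)-5-methoxy-2-(methoxymethoxy)phenyl]-3-(2,3,4-trimethoxyphenyl)prop-2-en-1-one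
Product: 14 rac-[(2R,3S)-3-(2,3,4-trimethoxyphenyl)oxiran-2-yl][4,6-bis(benzyloxy)-5-methoxy-2-(methoxymethoxy)phenyl]methanone (trans epoxide, racemate, 2R,3S enantiomer drawn)
Conditions: 30% aq. H2O2, NaOH (cat.), MeOH/THF, 0 °C to rt; used without chromatography
Reagents that add atoms: hydrogen peroxide, OO
Why: Weitz–Scheffer nucleophilic epoxidation: conjugate addition of hydroperoxide anion and closure of the freely rotating enolate onto the O–O bond should give the trans epoxide as a racemate (relative configuration set by the preference for aroyl and aryl groups on opposite faces, no absolute control needed), and the MOM ether prevents Algar–Flynn–Oyamada cyclisation.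

Step 9
Reactants: 14 rac-[(2R,3S)-3-(2,3,4-trimethoxyphenyl)oxiran-2-yl][4,6-bis(benzyloxy)-5-methoxy-2-(methoxymethoxy)phenyl]methanone
Product: 15 3-[4,6-bis(benzyloxy)-5-methoxy-2-(methoxymethoxy)phenyl]-3-oxo-2-(2,3,4-trimethoxyphenyl)propanal (racemic, in equilibrium with its enol)
Conditions: BF3·OEt2, CH2Cl2, −20 to 0 °C, short contact; then aq. NaHCO3
Reagents that add atoms: none
Why: Coordination of BF3 to the oxirane oxygen weakens the C–O bond at the carbon attached to ring B, which opens toward a benzylic cation because the ortho and para methoxy groups of ring B donate into it, whereas the carbon next to the carbonyl cannot support positive charge. The ring A aroyl group then migrates from the α-carbon to this cationic centre, which creates the future C3–C4 bond and leaves the α-carbon as the C2 aldehyde (largely enolised and chelated). The closest known reaction type is the Lewis acid induced 1,2-acyl shift of chalcone epoxides to 2-aryl-3-oxopropanals, a Meinwald-type epoxide rearrangement in which acyl rather than hydride migrates. No ring is closed, and the one new stereocentre (the carbon bearing ring B) forms as an enolisable racemate that disappears when ring C aromatises, so no stereocontrol is required. The step needs regioselective opening at the ring B benzylic carbon, which the electron-rich ring B secures, and aroyl in preference to hydride migration, which is the normal course for chalcone epoxides under BF3 (a hydride shift would give a 1,3-diketone). Low temperature, short contact and a bicarbonate quench should keep the MOM acetal in place and prevent loss of the formyl group.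

Step 10
Reactants: 15 3-[4,6-bis(benzyloxy)-5-methoxy-2-(methoxymethoxy)phenyl]-3-oxo-2-(2,3,4-trimethoxyphenyl)propanal
Product: 18 5,7-bis(benzyloxy)-6-methoxy-3-(2,3,4-trimethoxyphenyl)-4H-chromen-4-one, via free phenol 16 (not isolated), via 2-hydroxyisoflavanone 17 (not isolated)
Conditions: HCl (ca. 1 M), MeOH/THF, 50 °C
Reagents that add atoms: none
Why: Acid-catalysed cleavage of the MOM acetal frees the phenol, which adds to the formyl carbon (6-exo-trig hemiacetal formation), and the resulting 2-hydroxyisoflavanone dehydrates to the aromatic pyranone; as the other ortho oxygen of ring A is still benzylated, ring C can close only through the future O1.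

Step 11
Reactants: 18 5,7-bis(benzyloxy)-6-methoxy-3-(2,3,4-trimethoxyphenyl)-4H-chromen-4-one
Product: 19 5,7-dihydroxy-6-methoxy-3-(2,3,4-trimethoxyphenyl)-4H-chromen-4-one (target)
Conditions: H2 (1 atm), 10% Pd/C, EtOAc/MeOH, rt
Reagents that add atoms: none
Why: Hydrogenolysis of the two aryl benzyl ethers over Pd/C under mild conditions, to which methyl ethers and the chromone ring are expected to be inert when the reaction is stopped after uptake of two equivalents of H2.

Compound list

1 | methyl 3,5-dihydroxy-4-methoxybenzoate | COC(=O)c1cc(O)c(OC)c(O)c1 | starting material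
2 | benzyl bromide | BrCc1ccccc1 | starting material
3 | methyl 3,5-bis(benzyloxy)-4-methoxybenzoate | COC(=O)c1cc(OCc2ccccc2)c(OC)c(OCc2ccccc2)c1 | intermediate
4 | [3,5-bis(benzyloxy)-4-methoxyphenyl]methanol | OCc1cc(OCc2ccccc2)c(OC)c(OCc2ccccc2)c1 | intermediate
5 | 3,5-bis(benzyloxy)-4-methoxybenzaldehyde | O=Cc1cc(OCc2ccccc2)c(OC)c(OCc2ccccc2)c1 | intermediate
6 | 3,5-bis(benzyloxy)-4-methoxyphenyl formate (not isolated) | O=COc1cc(OCc2ccccc2)c(OC)c(OCc2ccccc2)c1 | intermediate
7 | 3,5-bis(benzyloxy)-4-methoxyphenol | Oc1cc(OCc2ccccc2)c(OC)c(OCc2ccccc2)c1 | intermediate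
8 | 1,3-bis(benzyloxy)-2-methoxy-5-(methoxymethoxy)benzene | COCOc1cc(OCc2ccccc2)c(OC)c(OCc2ccccc2)c1 | intermediate
9 | N-methoxy-N-methylacetamide | CC(=O)N(C)OC | starting material
10 | [2,4-bis(benzyloxy)-3-methoxy-6-(methoxymethoxy)phenyl]lithium (not isolated) | [Li]c1c(OCOC)cc(OCc2ccccc2)c(OC)c1OCc1ccccc1 | intermediate
11 | 1-[4,6-bis(benzyloxy)-5-methoxy-2-(methoxymethoxy)phenyl]ethan-1-one | CC(=O)c1c(OCOC)cc(OCc2ccccc2)c(OC)c1OCc1ccccc1 | intermediate
12 | 2,3,4-trimethoxybenzaldehyde | COc1ccc(C=O)c(OC)c1OC | starting material
13 | (E)-1-[4,6-bis(benzyloxy)-5-methoxy-2-(methoxymethoxy)phenyl]-3-(2,3,4-trimethoxyphenyl)prop-2-en-1-one | COCOc1cc(OCc2ccccc2)c(OC)c(OCc2ccccc2)c1C(=O)/C=C/c1ccc(OC)c(OC)c1OC | intermediate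
14 | rac-[(2R,3S)-3-(2,3,4-trimethoxyphenyl)oxiran-2-yl][4,6-bis(benzyloxy)-5-methoxy-2-(methoxymethoxy)phenyl]methanone (trans, racemic, one enantiomer drawn) | COCOc1cc(OCc2ccccc2)c(OC)c(OCc2ccccc2)c1C(=O)[C@@H]1O[C@H]1c1ccc(OC)c(OC)c1OC | intermediate
15 | 3-[4,6-bis(benzyloxy)-5-methoxy-2-(methoxymethoxy)phenyl]-3-oxo-2-(2,3,4-trimethoxyphenyl)propanal (racemic, enolisable) | COCOc1cc(OCc2ccccc2)c(OC)c(OCc2ccccc2)c1C(=O)C(C=O)c1ccc(OC)c(OC)c1OC | intermediate
16 | 3-[4,6-bis(benzyloxy)-2-hydroxy-5-methoxyphenyl]-3-oxo-2-(2,3,4-trimethoxyphenyl)propanal (racemic, not isolated) | O=CC(C(=O)c1c(O)cc(OCc2ccccc2)c(OC)c1OCc1ccccc1)c1ccc(OC)c(OC)c1OC | intermediate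
17 | 5,7-bis(benzyloxy)-2-hydroxy-6-methoxy-3-(2,3,4-trimethoxyphenyl)-2,3-dihydro-4H-chromen-4-one (racemic mixture of diastereomers, not isolated) | OC1Oc2cc(OCc3ccccc3)c(OC)c(OCc3ccccc3)c2C(=O)C1c1ccc(OC)c(OC)c1OC | intermediate
18 | 5,7-bis(benzyloxy)-6-methoxy-3-(2,3,4-trimethoxyphenyl)-4H-chromen-4-one | COc1ccc(-c2coc3cc(OCc4ccccc4)c(OC)c(OCc4ccccc4)c3c2=O)c(OC)c1OC | intermediate
19 | 5,7-dihydroxy-6-methoxy-3-(2,3,4-trimethoxyphenyl)-4H-chromen-4-one | COc1ccc(-c2coc3cc(O)c(OC)c(O)c3c2=O)c(OC)c1OC | target

Total step count: 11
Longest linear sequence: 11 steps (1 to 19); compounds 2, 9 and 12 enter as purchased materials.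

Steps most likely to fail

Step 9. The epoxide may open without acyl shift (hydride shift, or capture of the benzylic cation by a ring A oxygen after premature loss of the MOM group), or the product may lose its formyl group on extended exposure to the Lewis acid. The fallback sets out from chalcone 13 and replaces the epoxide rearrangement by an oxidative 1,2-aryl shift. Tl(NO3)3·3H2O in MeOH/HC(OMe)3 at rt adds trivalent thallium to the enone, and ring B moves from the β- to the α-carbon as monovalent thallium departs. This should give the dimethyl acetal 1-[4,6-bis(benzyloxy)-5-methoxy-2-(methoxymethoxy)phenyl]-3,3-dimethoxy-2-(2,3,4-trimethoxyphenyl)propan-1-one F1, which has the same carbon connectivity as 15. Under the HCl/MeOH conditions of step 10, F1 should lose its MOM group and both acetal methoxy groups and close ring C, so the route is rejoined at compound 18.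

Step 6. n-BuLi may deprotonate a benzylic OCH2 position in competition with the ring, which would lead to Wittig rearrangement of a benzyl ether. The fallback sets out from compound 8 and installs the metal by halogen exchange instead of deprotonation. NBS in MeCN at 0 °C should brominate one of the two equivalent, highly activated ring positions to give 1,3-bis(benzyloxy)-4-bromo-2-methoxy-5-(methoxymethoxy)benzene F2. Bromine–lithium exchange with n-BuLi in THF at −78 °C, where benzylic deprotonation cannot compete, regenerates aryllithium 10, and acylation with 9 returns to the route at compound 11.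

Step 8. Conjugate addition of hydroperoxide to the twisted, electron-rich enone may be sluggish, and the acid-sensitive epoxide may open by solvolysis during long reaction times. The fallback sets out from compound 8 and builds the epoxide by C–C bond formation instead of oxidation. Aryllithium 10 is acylated with 2-chloro-N-methoxy-N-methylacetamide (ClCC(=O)N(C)OC) to give 1-[4,6-bis(benzyloxy)-5-methoxy-2-(methoxymethoxy)phenyl]-2-chloroethan-1-one F3. Darzens condensation of F3 with aldehyde 12 (NaOMe, MeOH/THF, 0 °C) should give the trans epoxy ketone directly, so the route is rejoined at compound 14.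

Further compounds

F1 | step 9 | 1-[4,6-bis(benzyloxy)-5-methoxy-2-(methoxymethoxy)phenyl]-3,3-dimethoxy-2-(2,3,4-trimethoxyphenyl)propan-1-one (racemic) | COCOc1cc(OCc2ccccc2)c(OC)c(OCc2ccccc2)c1C(=O)C(C(OC)OC)c1ccc(OC)c(OC)c1OC
F2 | step 6 | 1,3-bis(benzyloxy)-4-bromo-2-methoxy-5-(methoxymethoxy)benzene | COCOc1cc(OCc2ccccc2)c(OC)c(OCc2ccccc2)c1Br
F3 | step 8 | 1-[4,6-bis(benzyloxy)-5-methoxy-2-(methoxymethoxy)phenyl]-2-chloroethan-1-one | COCOc1cc(OCc2ccccc2)c(OC)c(OCc2ccccc2)c1C(=O)CCl
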